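The earlier runs and the new flask were generated by integration for an exercise; scatter was added.

1. Start from the constants. Let k_L and k_Z belong to G + Q + L and G + Q + Z. Both steps carry the same factor [G][Q], so L and Z run on one clock. At each turn of that clock, L reacts s = k_L/k_Z times as readily as Z; s is the selectivity factor.

in all of them: L 0.50 M; Z 0.50 M; Q 0.29 mol%

| run | G | remark | time |
|---|---|---|---|
| Saturday's | 2.1 equiv | run made earlier |  |
| Sunday's | 3.3 equiv | run made earlier |  |
| flask | 1.50 equiv |  | 12 h |

- Saturday's (time / h: Z / %, L / %, J / %): 1.33: 46.6, 0, 39.1; 3.00: 46.2, 0.2, 32.2; 4.00: 44.3, 0.4, 29.9; 6.00: 43.5, 1.1, 28.9; 8.00: 42.4, 0, 29.3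
- Sunday's (time / h: Z / %, L / %, J / %): 0.667: 47.2, 0.2, 43.0; 2.00: 43.8, 0.4, 35.1; 3.00: 42.2, 0, 30.8; 5.00: 39.1, 0, 30.9; 8.00: 38.1, 0, 29.1

(readings scatter by 1 percentage point)

- whether the excess of Z over L among what is left of the two reaches 95% by 12 h (no / yes)
- the highest excess of Z over L among what is left of the two up to 12 h

- Q is single-handed; L and Z are mirror images of each other, charged as a racemate, each of them at the stated concentration
- reactions considered so far: 2 G -> D; G + Q + L -> Q + J; G + Q + Z -> Q + E; J <-> E; 2 Q <-> X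

2. Note the oddity. L and Z are charged alike, yet Sunday's run at 0.667 h reads L 0.2% beside Z 47.2%. Z has lost 2.8 percentage points.

3. Clear it up. Define the gap g = ln(Z/L). It starts at zero and grows s−1 times as fast as ln Z falls, so where s is large, a small loss of Z buys a wide gap.

4. Write the bill. An excess e needs g = ln((1+e)/(1−e)). For 95%, that gap bill is 3.66.

5. Test it on Sunday's run. Beside that Z, the bill allows L up to 1.21%. One reading scatters by 1 point, so the L reading is thin alone, but the next one, 0.4% beside Z 43.8%, stands below its own ceiling of 1.13% too.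

6. Pay it in the flask. Take Z as unchanged: the bill then removes about 97.4% of L, at one G each. The flask charges 1.50 equiv of G, counted on L. Less G slows the clock but leaves s alone. I reckon yes.

7. Read the forecast: yes, top 99.5%, range 96.5% to 100%; “the L exponent needed for 95% ee (about 3.7) is well within reach”.

The flask gives yes, with a top of 100%.

    2 G → D (k = 1.30 × 10⁻⁴ M⁻¹ s⁻¹)
    G + Q + L → Q + J (k = 9.90 M⁻² s⁻¹)
    G + Q + Z → Q + E (k = 0.0600 M⁻² s⁻¹)
    J ⇌ E (k = 8.10 × 10⁻⁵ s⁻¹)
    2 Q ⇌ X (K = 1800 M⁻¹, k = 3.60 M⁻¹ s⁻¹)

Its excess passes 95% at 0.632 h, with Z at 48.9%. Apply the bill there: L stood at Z·exp(−3.66), which is 1.26%.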